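# Proposed synthesis of (2S)-5,7-dihydroxy-4'-methoxy-6-(3-methylbut-2-enyl)flavanone (9)

## The problem

Target 9 has a phloroglucinol-type ring A fused to the dihydropyranone ring C, a 4-methoxyphenyl ring B on C2, and one five-carbon chain on C6. If a flavanone is the starting point no ring has to be built, so the real problem is the position of the chain. C6 and C8 are both electron-rich CH carbons flanked by oxygen, and direct prenylation of such a ring attacks both of them and the phenol oxygens as well. The only stereocentre, C2 (S), is benzylic, bears O1 and lies β to the C4 ketone. It has no neighbouring centre to control or be controlled by, and it is lost whenever ring C opens reversibly to the chalcone form, readily in base and more slowly under hot protic or Lewis acid. The prenyl alkene C2''=C3'' sits between the 5- and 7-hydroxyls and cyclises onto either under acid to a dimethylchroman, so the closing steps must be near neutral. The two phenols differ: the 5-hydroxyl is hydrogen-bonded to the C4 carbonyl, while the 7-hydroxyl is free and more acidic, so O7 can be masked alone. Two features make the key step possible. First, O5 has only one open ortho carbon, C6, because the other, C4a, is the ring-fusion carbon that carries C4; a group delivered from O5 by a [3,3] shift can therefore arrive only at C6. Second, the chain ends in the trisubstituted alkene C2''=C3'', which is what cross-metathesis of a C6 allyl group with 2-methyl-2-butene (7) leaves behind, and its isopropylidene end has no geometry to set.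

## Retrosynthesis

**9 ⇒ 8 (O7–acyl bond).** The ester bond at O7 is cut last. An acetate is preferred here to a silyl ether or an acetal because it can leave by neutral acyl transfer. Fluoride would generate a basic phenoxide next to a base-labile C2, and acid would close a chroman from the prenyl group and a neighbouring phenol. Precursor 8 differs from 9 by one acetyl group, and the forward step must touch only an aryl ester.

**8 ⇒ 6 + 7 (C2''=C3'').** The chain is cut at its double bond rather than at C6–C1''. Cutting C6–C1'' leads back to an electrophilic or cross-coupling prenylation of ring A and reopens the C6/C8 question. Cutting C2''=C3'' leads to a C6 allyl group, which is the natural outcome of a sigmatropic shift from O5, and to 7, a cheap liquid that can serve as co-solvent. The precursor, (2S)-7-acetoxy-6-allyl-5-hydroxy-4'-methoxyflavanone (6), is smaller by two carbons and carries a terminal alkene, the most reactive alkene class in metathesis. The forward reaction needs chemoselectivity only: cross- rather than self-metathesis, no migration of the allyl double bond, and tolerance of the chelated 5-hydroxyl, the ketone and the aryl ester. It creates no alkene geometry and no stereocentre.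

**6 ⇒ 4, through 5 (C6–C1'').** The C6–C1'' bond of 6 is cut while the far allyl carbon is reconnected to O5, which is the retron of an aromatic Claisen rearrangement. The precursor is the 5-O-allyl ether 4, and the shift passes through dienone 5. The alternative of placing a complete prenyl group on O5 is rejected: it would arrive at C6 as the 1,1-dimethylallyl isomer and would be expected to move on to C8 by a Cope shift before the dienone enolises. The unsubstituted allyl group arrives, 5 enolises to the phenol, and the group stays at C6. This is why the prenyl group is assembled in two stages. The forward shift must run at a temperature C2 tolerates, which calls for Lewis-acid catalysis rather than a purely thermal rearrangement.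

**4 ⇒ 2 + 3 (O5–CH2).** The allyl ether bond is cut to the 7-monoacetate 2 and allyl alcohol (3). A Mitsunobu etherification is preferred to allyl halide with carbonate base, because such bases open ring C. Compound 2 has a single free hydroxyl, so no selectivity question arises. The forward reaction is asked to alkylate a hydrogen-bonded, hindered phenol.

**2 ⇒ 1 (O7–acetyl).** Removing the acetate gives (2S)-isosakuranetin (1), which already holds all three rings, the 4'-methyl ether and C2 in the required configuration. The forward step is monoacylation of the non-chelated 7-hydroxyl in the presence of the chelated 5-hydroxyl.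

## Roads not taken

**Alternative 1:** Ring C is cut at C3–C4 and O1–C2. In the forward direction a chiral Brønsted acid would release an alkoxy ortho-quinone methide from the salicylaldehyde dimethyl acetal A1, and this would add 4-methoxystyrene A2 in a [4+2] cycloaddition to give the 4-methoxychroman A3.
- Merits: the route is convergent, and ring C and C2 come from one catalytic step on achiral partners. Either enantiomer is available, and nothing depends on the supply or purity of a natural flavanone. In these respects it is better than the chosen plan.
- Weak points:
  - A1 must already carry the prenyl group between two protected oxygens, so the regiochemical problem is only moved to an earlier arene.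
  - The prenyl alkene is a second electron-rich alkene in an acidic medium that generates a cationic intermediate.
  - The methide carbon is flanked by the protected C5 oxygen, which crowds the chiral ion pair.
  - A3 is at the wrong oxidation level. The C4 methyl ether must be converted to the ketone in further operations, which erases the C4 centre the key step set, and two methoxymethyl ethers must then leave under acid beside the prenyl group.
- Comparison: the chosen plan offers five steps from a compound that already has every ring, no redox adjustment, and no acid once the alkene is in place.

**Alternative 2:** The C2–C3 bond is cut. The diazoketone A4, which carries ring B as a 4-methoxybenzyl ether on O1, would be decomposed by a chiral dirhodium tetracarboxylate Rh2(O2CR*)4 (divalent rhodium). The carbenoid at C3 would insert into a benzylic C–H bond to close ring C and give the bis-silyl flavanone A5.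
- Merits: C2 is created by the catalyst, ring B enters as a cheap ether, and A5 is already at the flavanone oxidation level.
- Weak points:
  - The carbenoid can attack the O1 lone pair instead. The resulting oxonium ylide undergoes a [1,2] benzyl shift and closes a five-membered rather than the six-membered ring, a well-known competitor of insertion.
  - The prenyl alkene is a cyclopropanation partner for a second molecule.
  - Enantioselective insertion next to oxygen with six-membered ring closure has narrower precedent than five-membered closure.
  - A4 requires a fully substituted benzoic acid derivative and a diazoketone synthesis at a crowded carbonyl.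
  - The final desilylation passes through phenoxides, which endanger C2.
- Comparison: this road is better than the chosen plan only in its independence from the chiral pool. The chosen plan has no competing pathway of comparable weight in any step and never makes or breaks a bond at C2.

**Alternative 3:** The C2–C1' bond is cut. 4-Methoxyphenylboronic acid A7 would add to the enone of the 6-prenylchromone A6 under a chiral diene or bisphosphine complex of monovalent rhodium, giving the bis(methoxymethyl) flavanone A8 with catalyst control at C2.
- Merits: this is the best-precedented asymmetric reaction type of the three, ring B is introduced convergently, and A8 is already a flavanone. If 1 proved partly racemic, or if the (2R) enantiomer were wanted, this would be the better road.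
- Weak points:
  - A chromone with an oxygen substituent at C5, peri to the carbonyl, and a second donor at C7 is a poor acceptor.
  - The aqueous base that usually accompanies boronic acid additions can open ring C of A8.
  - A6 must be made with the prenyl group already at C6. That again needs a blocked-ortho Claisen shift and a metathesis, or an equivalent, on top of a chromone synthesis, so the route is roughly twice as long.
  - The methoxymethyl ethers leave only under acid beside the prenyl group.
- Comparison: the chosen plan takes C2 from 1 untouched, ends with a neutral deprotection, and reaches 9 in five steps.

Key step: step 4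

Assumption: commercial isosakuranetin of natural origin is taken to be the (2S) enantiomer 1 in high enantiomeric purity; C2 is inherited and never re-made, so its purity is to be checked on a chiral stationary phase before use and again after steps 3 and 5.

## Route

Step 1
Reactants: 1 (2S)-isosakuranetin [(2S)-5,7-dihydroxy-2-(4-methoxyphenyl)chroman-4-one]
Product: 2 (2S)-7-acetoxy-5-hydroxy-4'-methoxyflavanone
Conditions: Ac2O (1.1 equiv), pyridine, CH2Cl2, 0 °C → rt
Reagents that add atoms: acetic anhydride, CC(=O)OC(C)=O
Why: Selective O-acylation of the free, more acidic 7-hydroxyl; the 5-hydroxyl is tied up in a hydrogen bond to the C4 carbonyl and is hindered, so it should stay unacylated with one equivalent of anhydride, and pyridine at this temperature is too weak a base to open ring C.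

Step 2
Reactants: 2 (2S)-7-acetoxy-5-hydroxy-4'-methoxyflavanone; 3 allyl alcohol (prop-2-en-1-ol)
Product: 4 (2S)-7-acetoxy-5-allyloxy-4'-methoxyflavanone
Conditions: PPh3, DIAD, THF, 0 °C → rt
Reagents that add atoms: none
Why: Mitsunobu etherification: the 5-hydroxyl, the only acidic hydroxyl left, protonates the phosphine–azodicarboxylate betaine and its phenoxide displaces triphenylphosphine oxide from the allyloxyphosphonium ion at the primary carbon; no base stronger than the hydrazide anion is present, so ring C should stay closed, C2 untouched and the aryl acetate intact.

Step 3
Reactants: 4 (2S)-7-acetoxy-5-allyloxy-4'-methoxyflavanone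
Product: 6 (2S)-7-acetoxy-6-allyl-5-hydroxy-4'-methoxyflavanone, via C6-allyl cyclohexadienone 5 (not isolated)
Conditions: Eu(fod)3 [tris(6,6,7,7,8,8,8-heptafluoro-2,2-dimethyloctane-3,5-dionato)europium, trivalent europium] (10 mol %), CHCl3, 60–70 °C, sealed tube
Reagents that add atoms: none
Why: Lewis-acid-catalysed aromatic Claisen rearrangement: the oxophilic lanthanide binds the C4 carbonyl and O5 as a chelate, weakens the O5–CH2 bond and lets the [3,3] shift run far below the purely thermal range; C4a is fully substituted, so the allyl terminus can bond only to C6, and dienone 5 should enolise to the chelated 5-phenol before any Cope shift toward C8; C2 is a spectator.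

Step 4
Reactants: 6 (2S)-7-acetoxy-6-allyl-5-hydroxy-4'-methoxyflavanone; 7 2-methyl-2-butene
Product: 8 (2S)-7-acetoxy-5-hydroxy-4'-methoxy-6-(3-methylbut-2-enyl)flavanone
Conditions: second-generation Grubbs catalyst RuCl2(H2IMes)(PCy3)(=CHPh) (divalent ruthenium, 5 mol %), 7 (large excess)/CH2Cl2, rt → 40 °C, sealed tube
Reagents that add atoms: none
Why: Olefin cross-metathesis by the Chauvin mechanism: after phosphine loss the ruthenium alkylidene forms a ruthenacyclobutane with the terminal alkene of 6, and cycloreversion leaves the substrate on the metal or removes its =CH2 end. A second ruthenacyclobutane with 7 then transfers the isopropylidene end to C2'', while the ethylidene end of 7 and the lost methylene leave together as propene. The closest known reaction type is the cross-metathesis of allyl arenes with 2-methyl-2-butene to prenyl arenes under this catalyst. No ring closes and no stereocentre is formed; the isopropylidene terminus has no geometry, and the position on ring A was fixed in step 3. Cross- rather than self-metathesis is secured by using 7 as co-solvent and by the product's trisubstituted alkene, which is nearly inert to the catalyst and acts as a sink; any but-2-enyl intermediate from transfer of the ethylidene end is still a disubstituted alkene and should re-enter the cycle. Migration of the allyl double bond into conjugation is held back by fresh, hydride-free catalyst and a low temperature. The 5-hydroxyl is engaged in its hydrogen bond to C4=O and should not bind ruthenium, and the neutral medium leaves C2, the acetate and the new prenyl group alone.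

Step 5
Reactants: 8 (2S)-7-acetoxy-5-hydroxy-4'-methoxy-6-(3-methylbut-2-enyl)flavanone
Product: 9 (2S)-5,7-dihydroxy-4'-methoxy-6-(3-methylbut-2-enyl)flavanone
Conditions: NH4OAc, MeOH/H2O (4:1), rt
Reagents that add atoms: none
Why: Neutral acyl transfer from the aryl acetate to methanol, buffered by ammonium acetate; the aryl ester is by far the most reactive acyl group present, and the medium is neither basic enough to open ring C nor acidic enough to cyclise a phenol onto the prenyl alkene, so C2 and the chain should be preserved.

## Compound list

1 | (2S)-isosakuranetin, (2S)-5,7-dihydroxy-2-(4-methoxyphenyl)chroman-4-one | COc1ccc([C@@H]2CC(=O)c3c(O)cc(O)cc3O2)cc1 | starting material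
2 | (2S)-7-acetoxy-5-hydroxy-4'-methoxyflavanone | COc1ccc([C@@H]2CC(=O)c3c(O)cc(OC(C)=O)cc3O2)cc1 | intermediate
3 | allyl alcohol (prop-2-en-1-ol) | C=CCO | starting material
4 | (2S)-7-acetoxy-5-allyloxy-4'-methoxyflavanone | COc1ccc([C@@H]2CC(=O)c3c(OCC=C)cc(OC(C)=O)cc3O2)cc1 | intermediate
5 | (2S)-7-acetoxy-6-allyl-2-(4-methoxyphenyl)-2,3-dihydro-6H-chromene-4,5-dione (ortho-dienone, both C6 epimers) | COc1ccc([C@@H]2CC(=O)C3=C(C=C(OC(C)=O)C(CC=C)C3=O)O2)cc1 | intermediate
6 | (2S)-7-acetoxy-6-allyl-5-hydroxy-4'-methoxyflavanone | COc1ccc([C@@H]2CC(=O)c3c(cc(OC(C)=O)c(CC=C)c3O)O2)cc1 | intermediate
7 | 2-methyl-2-butene | CC=C(C)C | starting material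
8 | (2S)-7-acetoxy-5-hydroxy-4'-methoxy-6-(3-methylbut-2-enyl)flavanone | COc1ccc([C@@H]2CC(=O)c3c(cc(OC(C)=O)c(CC=C(C)C)c3O)O2)cc1 | intermediate
9 | (2S)-5,7-dihydroxy-4'-methoxy-6-(3-methylbut-2-enyl)flavanone | COc1ccc([C@@H]2CC(=O)c3c(cc(O)c(CC=C(C)C)c3O)O2)cc1 | target

## Step count and least certain steps

Total step count: 5. Longest linear sequence: 5 steps (1 → 2 → 4 → 6 → 8 → 9).

**Step 4 (key step).**
- Risk: migration of the allyl double bond into conjugation with ring A, caused by ruthenium hydride species from catalyst decay and helped by the neighbouring phenol. Metathesis of the resulting propenyl arene would shorten the chain by one carbon.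
- Risk: incomplete exchange that stalls after transfer of the ethylidene end.
- Risk: slow turnover if the ortho phenol and the alkene hold the metal together.
- Fallback: it sets out from 6 and returns at 9. It gives up the free phenol rather than adjusting the catalyst. Compound 6 is acetylated at O5 (Ac2O, DMAP, pyridine, CH2Cl2) to (2S)-5,7-diacetoxy-6-allyl-4'-methoxyflavanone F1, which has no acidic or chelating hydroxyl. Cross-metathesis of F1 with 7 should give (2S)-5,7-diacetoxy-4'-methoxy-6-(3-methylbut-2-enyl)flavanone F2. Both acetates are then removed together with NH4OAc in aqueous methanol to give 9.

**Step 3.**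
- Risk: partial loss of configuration at C2 through Lewis-acid-assisted opening and reclosure of ring C at the temperature the shift needs.
- Risk: a second sigmatropic shift of 5 toward C8 before it enolises.
- Risk: hydrolysis of the O7 acetate by water carried on the lanthanide.
- Fallback: it sets out from 2 and returns at 6. It replaces the sigmatropic shift by a cross-coupling. Compound 2 is iodinated ortho to the 5-hydroxyl with benzyltrimethylammonium dichloroiodate and CaCO3 in CH2Cl2/MeOH to (2S)-7-acetoxy-5-hydroxy-6-iodo-4'-methoxyflavanone F3. Stille coupling of F3 with allyltributylstannane under Pd(PPh3)4 (zerovalent palladium) in toluene should give 6. The cost is that C6 over C8 is then steered by the chelated phenol and no longer enforced by a blocked ortho carbon.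

**Step 2.**
- Risk: slow etherification of the hydrogen-bonded, hindered 5-hydroxyl, so that the betaine is consumed by alkylation of the hydrazide instead.
- Risk: acyl transfer from O7 in the mildly basic betaine medium.
- Fallback: it sets out from 2 and returns at 4. It changes the electrophile from an oxyphosphonium ion to a π-allyl complex. Tsuji–Trost O-allylation with allyl tert-butyl carbonate and Pd(PPh3)4 (zerovalent palladium) in THF generates tert-butoxide only transiently on decarboxylation, and the phenol quenches it at once. No new compound is made.

**Step 5.**
- Risk: slow cleavage with long exposure of the flavanone.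
- Risk: erosion of C2 if the medium drifts basic as the phenol is released.
- Fallback: it sets out from 8 and returns at 9. Enzymatic alcoholysis with immobilised Candida antarctica lipase B and n-butanol in tert-butyl methyl ether proceeds through an acyl-enzyme at neutral pH, without water or ionic base. No new compound is made.

## Further compounds

F1 | step 4 | (2S)-5,7-diacetoxy-6-allyl-4'-methoxyflavanone | COc1ccc([C@@H]2CC(=O)c3c(cc(OC(C)=O)c(CC=C)c3OC(C)=O)O2)cc1
F2 | step 4 | (2S)-5,7-diacetoxy-4'-methoxy-6-(3-methylbut-2-enyl)flavanone | COc1ccc([C@@H]2CC(=O)c3c(cc(OC(C)=O)c(CC=C(C)C)c3OC(C)=O)O2)cc1
F3 | step 3 | (2S)-7-acetoxy-5-hydroxy-6-iodo-4'-methoxyflavanone | COc1ccc([C@@H]2CC(=O)c3c(cc(OC(C)=O)c(I)c3O)O2)cc1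
F0 | step 2 | none | none
F0 | step 5 | none | none
A1 | alternative 1 | 6-hydroxy-2,4-bis(methoxymethoxy)-3-(3-methylbut-2-enyl)benzaldehyde dimethyl acetal | COC(OC)c1c(O)cc(OCOC)c(CC=C(C)C)c1OCOC
A2 | alternative 1 | 4-methoxystyrene | C=Cc1ccc(OC)cc1
A3 | alternative 1 | (2S,4S)-4-methoxy-2-(4-methoxyphenyl)-5,7-bis(methoxymethoxy)-6-(3-methylbut-2-enyl)chroman | COc1ccc([C@@H]2C[C@H](OC)c3c(cc(OCOC)c(CC=C(C)C)c3OCOC)O2)cc1
A4 | alternative 2 | 2-diazo-1-[2,4-bis(tert-butyldimethylsilyloxy)-6-(4-methoxybenzyloxy)-3-(3-methylbut-2-enyl)phenyl]ethanone | COc1ccc(COc2cc(O[Si](C)(C)C(C)(C)C)c(CC=C(C)C)c(O[Si](C)(C)C(C)(C)C)c2C(=O)C=[N+]=[N-])cc1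
A5 | alternative 2 | (2S)-5,7-bis(tert-butyldimethylsilyloxy)-4'-methoxy-6-(3-methylbut-2-enyl)flavanone | COc1ccc([C@@H]2CC(=O)c3c(cc(O[Si](C)(C)C(C)(C)C)c(CC=C(C)C)c3O[Si](C)(C)C(C)(C)C)O2)cc1
A6 | alternative 3 | 5,7-bis(methoxymethoxy)-6-(3-methylbut-2-enyl)chromen-4-one | O=c1ccoc2cc(OCOC)c(CC=C(C)C)c(OCOC)c12
A7 | alternative 3 | 4-methoxyphenylboronic acid | COc1ccc(B(O)O)cc1
A8 | alternative 3 | (2S)-4'-methoxy-5,7-bis(methoxymethoxy)-6-(3-methylbut-2-enyl)flavanone | COc1ccc([C@@H]2CC(=O)c3c(cc(OCOC)c(CC=C(C)C)c3OCOC)O2)cc1
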